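**Plan**
- Retrosynthesis: the O3–acyl bond of the vanillate is cut first (acylation of benzyl-protected epicatechin 11). Both stereocentres are then traced back to racemic flavan-3-one 10, and ring C is cut at C4–C4a and O1–C2.
- Feature used: ring A is a phloroglucinol, so C4a (ortho to the O1 hydroxyl) and O1 form a C,O-1,3-bisnucleophile. The chain C4–C3–C2, with oxygen on C3 and ring B on C2, maps onto an α-acyloxycinnamaldehyde (C4 = CHO, C2 = β-carbon), a 1,3-biselectrophile.
- Their boron-templated condensation gives the 1-oxatriene O1=C8a–C4a=C4–C3=C2 (an ortho-quinone methide), which closes ring C by oxa-6π electrocyclisation. The C3 enol ester that remains is a masked ketone.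
- Forward order: ring B aldehyde + acetylide (C3, C4) + pivalate give a propargylic ester, then the enal by gold-catalysed 1,2-acyloxy shift/oxidation (steps 1–2). Ring C is closed onto ring A (step 3) and the ketone is unmasked (step 4).
- Stereochemistry: C2 of ketone 10 is labile (α to C=O, benzylic, α-aryloxy), so one catalyst-controlled dynamic kinetic transfer hydrogenation (step 5) sets C2 (R) and C3 (R), cis. Acylation and hydrogenolysis (steps 6–7) do not touch them.

Key step: step 3

Assumption: in step 5 the (R,R) ligand antipode is assigned to the (2R,3R) alcohol by the usual model (the more substituted, π-rich C2 side of the ketone next to the η6-arene); this would be checked on a small scale and the mirror-image catalyst used if the sense is opposite.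

Step 1
Reactants: 1 3,4-bis(benzyloxy)benzaldehyde; 2 ethynylmagnesium bromide
Product: 4 1-[3,4-bis(benzyloxy)phenyl]prop-2-yn-1-yl pivalate (racemic), via bromomagnesium propargylic alkoxide 3 (not isolated)
Conditions: THF, 0 °C; then t-BuCOCl, 0 °C to rt
Reagents that add atoms: pivaloyl chloride, CC(C)(C)C(=O)Cl
Why: Grignard 1,2-addition of the acetylide to the aryl aldehyde and O-acylation of the magnesium alkoxide in the same flask; the carbinol stereocentre is erased in step 2, so no control is needed.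

Step 2
Reactants: 4 1-[3,4-bis(benzyloxy)phenyl]prop-2-yn-1-yl pivalate
Product: 5 (2Z)-3-[3,4-bis(benzyloxy)phenyl]-1-oxoprop-2-en-2-yl pivalate (α-pivaloyloxy cinnamaldehyde, ring B trans to CHO)
Conditions: [1,3-bis(2,6-diisopropylphenyl)imidazol-2-ylidene]AuCl (5 mol %), AgSbF6 (5 mol %), Ph2SO (2 equiv), CH2Cl2, rt
Reagents that add atoms: diphenyl sulfoxide, O=S(c1ccccc1)c1ccccc1
Why: cationic monovalent gold should trigger the 1,2-acyloxy migration typical of terminal propargylic carboxylates to a catalyst-bound vinylcarbenoid ArCH=C(OPiv)–CH=[Au], whose carbene carbon is oxidised by the sulfoxide (gold-catalysed oxidative rearrangement), giving the enal as the thermodynamically favoured (Z) isomer.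

Step 3
Reactants: 5 (2Z)-3-[3,4-bis(benzyloxy)phenyl]-1-oxoprop-2-en-2-yl pivalate; 6 3,5-bis(benzyloxy)phenol
Product: 9 5,7-bis(benzyloxy)-2-[3,4-bis(benzyloxy)phenyl]-2H-chromen-3-yl pivalate (racemic), via benzodioxaborin 7 (not isolated), via ortho-quinone methide 8 (not isolated)
Conditions: PhB(OH)2 (1.0 equiv), EtCO2H (0.3 equiv), toluene, reflux, Dean–Stark trap, argon
Reagents that add atoms: none
Why: Phenol 6 and PhB(OH)2 should form an aryloxyboronate that delivers the aldehyde carbon of 5 to the ortho carbon through a six-membered chelate (C4–C4a), giving benzodioxaborin 7, which on heating releases the boron template to unveil ortho-quinone methide 8, the 1-oxatriene O1=C8a–C4a=C4–C3=C2. This triene closes ring C by a thermal disrotatory oxa-6π electrocyclisation (O1–C2), restoring the aromaticity of ring A and leaving the C3=C4 enol pivalate. The closest known reaction type is the boronic-acid-mediated condensation of phenols with α,β-unsaturated aldehydes to 2H-chromenes, a formal [3+3] annulation. The six-membered pyran ring is therefore closed pericyclically and not by an ionic 6-endo addition, so ring B on C2 needs no cation-stabilising role here. C2 is formed without control (racemic) on purpose, because it becomes epimerisable in ketone 10 and is set in step 5. The step needs ortho-C attack instead of para-C or O attack and 1,2- instead of 1,4-addition: the boron chelate enforces ortho delivery to the aldehyde carbon, the two ortho positions of 6 are equivalent, the α-acyloxy group makes the β-carbon electron-rich and poor in conjugate addition, and the hindered pivalate resists acyl transfer to the phenol.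

Step 4
Reactants: 9 5,7-bis(benzyloxy)-2-[3,4-bis(benzyloxy)phenyl]-2H-chromen-3-yl pivalate
Product: 10 5,7-bis(benzyloxy)-2-[3,4-bis(benzyloxy)phenyl]chroman-3-one (racemic)
Conditions: K2CO3 (0.5 equiv), MeOH/THF, 0 °C to rt, argon; AcOH quench
Reagents that add atoms: none
Why: base-catalysed methanolysis of an enol ester (enolate as leaving group, comparable to an aryl ester) releases the enolate, which protonates at C4 to the ketone; oxygen is excluded because 3-chromanones autoxidise and self-condense under base.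

Step 5
Reactants: 10 5,7-bis(benzyloxy)-2-[3,4-bis(benzyloxy)phenyl]chroman-3-one
Product: 11 (2R,3R)-5,7-bis(benzyloxy)-2-[3,4-bis(benzyloxy)phenyl]chroman-3-ol (2,3-cis)
Conditions: RuCl[(R,R)-TsDPEN](p-cymene) (2 mol %), HCO2H (3 equiv), Et3N (6 equiv), DMF, 40 °C, argon
Reagents that add atoms: none
Why: Noyori–Ikariya asymmetric transfer hydrogenation under dynamic kinetic resolution: the C2–H (α to C=O, benzylic to ring B, α to O1) should enolise under the amine so that the enantiomers of 10 interconvert, while the chiral ruthenium hydride reduces the (2R) ketone faster and delivers hydride to the C3 face anti to the 2-aryl group, setting C2 (R) and C3 (R) cis in one step.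

Step 6
Reactants: 11 (2R,3R)-5,7-bis(benzyloxy)-2-[3,4-bis(benzyloxy)phenyl]chroman-3-ol; 12 4-(benzyloxy)-3-methoxybenzoic acid
Product: 13 (2R,3R)-5,7-bis(benzyloxy)-2-[3,4-bis(benzyloxy)phenyl]chroman-3-yl 4-(benzyloxy)-3-methoxybenzoate
Conditions: DCC (1.5 equiv), DMAP (0.2 equiv), CH2Cl2, rt
Reagents that add atoms: none
Why: Steglich esterification of the axial secondary C3 hydroxyl, as in the galloylation of benzylated epicatechins; only the acyl–O bond is formed, so neither stereocentre is touched.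

Step 7
Reactants: 13 (2R,3R)-5,7-bis(benzyloxy)-2-[3,4-bis(benzyloxy)phenyl]chroman-3-yl 4-(benzyloxy)-3-methoxybenzoate
Product: 14 (2R,3R)-2-(3,4-dihydroxyphenyl)-5,7-dihydroxychroman-3-yl 4-hydroxy-3-methoxybenzoate (target)
Conditions: H2 (1 atm), Pd(OH)2/C, THF/MeOH (1:1), rt
Reagents that add atoms: none
Why: hydrogenolysis of the five benzyl ethers under mild conditions, which should leave the benzoate ester, the ring C2–O1 bond and both stereocentres intact, as in the final step of epicatechin gallate syntheses.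

**Compound list**
1 | 3,4-bis(benzyloxy)benzaldehyde | O=Cc1ccc(OCc2ccccc2)c(OCc2ccccc2)c1 | starting material
2 | ethynylmagnesium bromide | C#C[Mg]Br | starting material
3 | bromomagnesium 1-[3,4-bis(benzyloxy)phenyl]prop-2-yn-1-olate (racemic, not isolated) | C#CC(O[Mg]Br)c1ccc(OCc2ccccc2)c(OCc2ccccc2)c1 | intermediate
4 | 1-[3,4-bis(benzyloxy)phenyl]prop-2-yn-1-yl pivalate (racemic) | C#CC(OC(=O)C(C)(C)C)c1ccc(OCc2ccccc2)c(OCc2ccccc2)c1 | intermediate
5 | (2Z)-3-[3,4-bis(benzyloxy)phenyl]-1-oxoprop-2-en-2-yl pivalate | O=C/C(OC(=O)C(C)(C)C)=C/c1ccc(OCc2ccccc2)c(OCc2ccccc2)c1 | intermediate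
6 | 3,5-bis(benzyloxy)phenol | Oc1cc(OCc2ccccc2)cc(OCc2ccccc2)c1 | starting material
7 | 5,7-bis(benzyloxy)-2-phenyl-4-[(1Z)-2-[3,4-bis(benzyloxy)phenyl]-1-(pivaloyloxy)ethenyl]-4H-1,3,2-benzodioxaborinine (racemic, not isolated) | CC(C)(C)C(=O)O/C(=C\c1ccc(OCc2ccccc2)c(OCc2ccccc2)c1)C1OB(c2ccccc2)Oc2cc(OCc3ccccc3)cc(OCc3ccccc3)c12 | intermediate
8 | 3,5-bis(benzyloxy)-6-[(2Z)-3-[3,4-bis(benzyloxy)phenyl]-2-(pivaloyloxy)prop-2-en-1-ylidene]cyclohexa-2,4-dien-1-one (ortho-quinone methide, exocyclic geometry undefined, not isolated) | CC(C)(C)C(=O)O/C(C=C1C(=O)C=C(OCc2ccccc2)C=C1OCc1ccccc1)=C\c1ccc(OCc2ccccc2)c(OCc2ccccc2)c1 | intermediate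
9 | 5,7-bis(benzyloxy)-2-[3,4-bis(benzyloxy)phenyl]-2H-chromen-3-yl pivalate (racemic) | CC(C)(C)C(=O)OC1=Cc2c(OCc3ccccc3)cc(OCc3ccccc3)cc2OC1c1ccc(OCc2ccccc2)c(OCc2ccccc2)c1 | intermediate
10 | 5,7-bis(benzyloxy)-2-[3,4-bis(benzyloxy)phenyl]chroman-3-one (racemic) | O=C1Cc2c(OCc3ccccc3)cc(OCc3ccccc3)cc2OC1c1ccc(OCc2ccccc2)c(OCc2ccccc2)c1 | intermediate
11 | (2R,3R)-5,7-bis(benzyloxy)-2-[3,4-bis(benzyloxy)phenyl]chroman-3-ol | O[C@@H]1Cc2c(OCc3ccccc3)cc(OCc3ccccc3)cc2O[C@@H]1c1ccc(OCc2ccccc2)c(OCc2ccccc2)c1 | intermediate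
12 | 4-(benzyloxy)-3-methoxybenzoic acid | COc1cc(C(=O)O)ccc1OCc1ccccc1 | starting material
13 | (2R,3R)-5,7-bis(benzyloxy)-2-[3,4-bis(benzyloxy)phenyl]chroman-3-yl 4-(benzyloxy)-3-methoxybenzoate | COc1cc(C(=O)O[C@@H]2Cc3c(OCc4ccccc4)cc(OCc4ccccc4)cc3O[C@@H]2c2ccc(OCc3ccccc3)c(OCc3ccccc3)c2)ccc1OCc1ccccc1 | intermediate
14 | (2R,3R)-2-(3,4-dihydroxyphenyl)-5,7-dihydroxychroman-3-yl 4-hydroxy-3-methoxybenzoate | COc1cc(C(=O)O[C@@H]2Cc3c(O)cc(O)cc3O[C@@H]2c2ccc(O)c(O)c2)ccc1O | target

Total step count: 7. Longest linear sequence: 7 steps (1 to 14).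

**Steps most likely to fail**

Step 3. The phenol may be alkylated at the para carbon or add in a conjugate sense to the enal, or the ortho-quinone methide may oligomerise before it cyclises. The fallback builds ring C from the other side with known reactions, setting out from 6 and 1 and coming back at 10. Ortho-formylation of 6 (MgCl2, Et3N, paraformaldehyde, MeCN, reflux) should give 2,4-bis(benzyloxy)-6-hydroxybenzaldehyde F1. Henry condensation of 1 with nitromethane (NH4OAc, AcOH, 100 °C) should give (E)-1,2-bis(benzyloxy)-4-(2-nitroethenyl)benzene F2. Base-mediated oxa-Michael/Henry/dehydration of F1 with F2 (DABCO, MeCN, 60 °C) should give 5,7-bis(benzyloxy)-2-[3,4-bis(benzyloxy)phenyl]-3-nitro-2H-chromene F3. Reductive hydrolysis of the conjugated nitroalkene (Fe powder, AcOH, 80 °C, as for nitrostyrenes to arylacetones) should give ketone 10.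

Step 5. Enolisation at C2 may be too slow relative to reduction, so that both enantiomers of 10 are reduced, or the catalyst may discriminate the ketone faces poorly; base-induced decomposition of the ketone is a further risk. The fallback sets out from 10 and comes back at 11. Substrate-controlled reduction with LiBH(s-Bu)3 (THF, −78 °C), with hydride delivered anti to the 2-aryl group, should give the racemic 2,3-cis alcohol F4. Esterification with (S)-2-methoxy-2-phenylacetic acid (DCC, DMAP, CH2Cl2) should give the diastereomeric esters (2R,3R)-chroman-3-yl (2S)-2-methoxy-2-phenylacetate F5 and (2S,3S)-chroman-3-yl (2S)-2-methoxy-2-phenylacetate F6, to be separated by chromatography or crystallisation. Saponification of F5 (LiOH, THF/MeOH/H2O, rt) returns 11.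

Step 2. The electron-rich propargylic ester may ionise, undergo 1,3-acyloxy shift to an allenyl ester, or the carbenoid may attack ring B intramolecularly (indene formation) before it is oxidised. The fallback sets out from 1 and comes back at 5. Horner–Wadsworth–Emmons olefination of 1 with ethyl 2-(tert-butyldimethylsilyloxy)-2-(diethoxyphosphoryl)acetate (LiN(SiMe3)2, THF, −78 °C to rt) should give ethyl (2Z)-3-[3,4-bis(benzyloxy)phenyl]-2-(tert-butyldimethylsilyloxy)prop-2-enoate F7. Reduction (i-Bu2AlH, CH2Cl2, −78 °C) should give (2Z)-3-[3,4-bis(benzyloxy)phenyl]-2-(tert-butyldimethylsilyloxy)prop-2-en-1-ol F8, and allylic oxidation (MnO2, CH2Cl2, rt) should give (2Z)-3-[3,4-bis(benzyloxy)phenyl]-2-(tert-butyldimethylsilyloxy)prop-2-enal F9. Desilylation (Bu4NF, AcOH, THF, 0 °C) should give the enol (2Z)-3-[3,4-bis(benzyloxy)phenyl]-2-hydroxyprop-2-enal F10, which is acylated in the same flask (pivaloyl chloride, Et3N, DMAP) to 5.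

**Further compounds**
F1 | step 3 | 2,4-bis(benzyloxy)-6-hydroxybenzaldehyde | O=Cc1c(O)cc(OCc2ccccc2)cc1OCc1ccccc1
F2 | step 3 | (E)-1,2-bis(benzyloxy)-4-(2-nitroethenyl)benzene | O=[N+]([O-])/C=C/c1ccc(OCc2ccccc2)c(OCc2ccccc2)c1
F3 | step 3 | 5,7-bis(benzyloxy)-2-[3,4-bis(benzyloxy)phenyl]-3-nitro-2H-chromene (racemic) | [O-][N+](=O)C1=Cc2c(OCc3ccccc3)cc(OCc3ccccc3)cc2OC1c1ccc(OCc2ccccc2)c(OCc2ccccc2)c1
F4 | step 5 | rac-cis-5,7-bis(benzyloxy)-2-[3,4-bis(benzyloxy)phenyl]chroman-3-ol (1:1 mixture of 11 and its enantiomer) | O[C@@H]1Cc2c(OCc3ccccc3)cc(OCc3ccccc3)cc2O[C@@H]1c1ccc(OCc2ccccc2)c(OCc2ccccc2)c1.O[C@H]1Cc2c(OCc3ccccc3)cc(OCc3ccccc3)cc2O[C@H]1c1ccc(OCc2ccccc2)c(OCc2ccccc2)c1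
F5 | step 5 | (2R,3R)-5,7-bis(benzyloxy)-2-[3,4-bis(benzyloxy)phenyl]chroman-3-yl (2S)-2-methoxy-2-phenylacetate | CO[C@H](C(=O)O[C@@H]1Cc2c(OCc3ccccc3)cc(OCc3ccccc3)cc2O[C@@H]1c1ccc(OCc2ccccc2)c(OCc2ccccc2)c1)c1ccccc1
F6 | step 5 | (2S,3S)-5,7-bis(benzyloxy)-2-[3,4-bis(benzyloxy)phenyl]chroman-3-yl (2S)-2-methoxy-2-phenylacetate | CO[C@H](C(=O)O[C@H]1Cc2c(OCc3ccccc3)cc(OCc3ccccc3)cc2O[C@H]1c1ccc(OCc2ccccc2)c(OCc2ccccc2)c1)c1ccccc1
F7 | step 2 | ethyl (2Z)-3-[3,4-bis(benzyloxy)phenyl]-2-(tert-butyldimethylsilyloxy)prop-2-enoate | CCOC(=O)/C(O[Si](C)(C)C(C)(C)C)=C/c1ccc(OCc2ccccc2)c(OCc2ccccc2)c1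
F8 | step 2 | (2Z)-3-[3,4-bis(benzyloxy)phenyl]-2-(tert-butyldimethylsilyloxy)prop-2-en-1-ol | OC/C(O[Si](C)(C)C(C)(C)C)=C/c1ccc(OCc2ccccc2)c(OCc2ccccc2)c1
F9 | step 2 | (2Z)-3-[3,4-bis(benzyloxy)phenyl]-2-(tert-butyldimethylsilyloxy)prop-2-enal | O=C/C(O[Si](C)(C)C(C)(C)C)=C/c1ccc(OCc2ccccc2)c(OCc2ccccc2)c1
F10 | step 2 | (2Z)-3-[3,4-bis(benzyloxy)phenyl]-2-hydroxyprop-2-enal | O=C/C(O)=C/c1ccc(OCc2ccccc2)c(OCc2ccccc2)c1
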